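Ring B, the 3,5-dibromo-2-hydroxyphenoxy ring, carries its OH (C2′) next to the ether carbon (C1′): it is the enol of an α-aryloxy-cyclohexadienone. The route therefore disconnects the C1′–O bond as a carbene O–H insertion. Ring B enters dearomatised, as the o-quinone diazide made from 2-amino-4,6-dibromophenol, whose diazo carbon is C1′; ring A enters as 2,4-dibromo-6-methoxyphenol. One rhodium-carbenoid insertion into the phenolic O–H forms the hindered diaryl ether bond, rearomatises ring B and fixes the OH/Br pattern of both rings, with all four bromines already in place and untouched by copper or palladium. Demethylation then gives the target.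

Key step: step 3

Remark on the chemistry: the target has no stereocentre and no resolvable axis, so it is achiral and the SMILES defines it fully; "single enantiomer" adds no requirement.

Step 1
Reactants: 1 guaiacol (2-methoxyphenol)
Product: 2 2,4-dibromo-6-methoxyphenol
Conditions: Br2 (2.0 equiv), AcOH, 0 °C → rt
Reagents that add atoms: bromine, BrBr
Why: Electrophilic aromatic bromination in which the free OH outranks OMe as director, so the bromines should enter para and then ortho to OH, and the twice-deactivated ring should resist a third bromination at this stoichiometry and temperature.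

Step 2
Reactants: 3 2-amino-4,6-dibromophenol
Product: 5 2,4-dibromo-6-diazocyclohexa-2,4-dien-1-one, via 3,5-dibromo-2-hydroxybenzenediazonium chloride 4 (not isolated)
Conditions: NaNO2, aq. HCl, 0 °C; then NaHCO3 to pH 6–7, extraction into CH2Cl2, solvent exchange to ClCH2CH2Cl; solution kept cold and dark, not taken to dryness
Reagents that add atoms: sodium nitrite, [Na+].[O-]N=O
Why: Diazotisation of an o-aminophenol, whose acidic diazonium phenol should lose its OH proton on buffering to give the neutral o-quinone diazide; all positions ortho and para to OH are substituted, which blocks C-nitrosation and self-coupling, and both bromines are meta to N2+ and so not activated for halide exchange.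

Step 3
Reactants: 5 2,4-dibromo-6-diazocyclohexa-2,4-dien-1-one; 2 2,4-dibromo-6-methoxyphenol
Product: 6 2,4-dibromo-6-(2,4-dibromo-6-methoxyphenoxy)phenol
Conditions: Rh2(esp)2 (1–2 mol %), 2 (3 equiv), ClCH2CH2Cl, 60–80 °C, slow addition of 5, dark
Reagents that add atoms: none
Why: Rh(II) should extrude N2 from 5 to give an electrophilic quinoid carbenoid with aryl-cation character at the former diazo carbon; the phenolic oxygen of 2 adds to give an oxonium ylide, and proton transfer to the neighbouring carbonyl oxygen delivers the phenol, with the regained aromaticity of ring B as driving force. The closest known reaction type is the Rh(II)-carbenoid O–H insertion of α-diazo ketones and quinone diazides into alcohols and phenols. No ring is closed and no stereocentre is formed. Regiochemistry is fixed by the precursors: the ether oxygen can only end up on the former diazo carbon, so ring B gets OH, Br, Br and OAr exactly as in the target, and ring A keeps the Br/Br/OMe pattern of 2. The step needs O–H insertion to win over arene C-functionalisation, azo coupling, Wolff ring contraction and attack on the product phenol: every ortho and para position of 2 is substituted and both rings are electron-poor, which should shut down C-arylation and azo coupling; metal-catalysed decomposition in the dark avoids the free carbene that undergoes Wolff contraction; excess 2 (recoverable) and slow addition of 5 keep the product phenol from competing. Rh(II) does not insert into C–Br bonds, so the four bromines that a Cu- or Pd-mediated etherification would endanger should survive.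

Step 4
Reactants: 6 2,4-dibromo-6-(2,4-dibromo-6-methoxyphenoxy)phenol
Product: 7 3,5-dibromo-2-(3,5-dibromo-2-hydroxyphenoxy)phenol (target)
Conditions: BBr3 (3 equiv), CH2Cl2, −78 °C → rt; then H2O
Reagents that add atoms: none
Why: BBr3 cleavage of an aryl methyl ether (Lewis acid complexation, then SN2 attack of bromide on the methyl group) should free the second phenol on aqueous work-up, while the diaryl ether and the aryl bromides are inert to the reagent.

Compound list
1 | guaiacol (2-methoxyphenol) | COc1ccccc1O | starting material
2 | 2,4-dibromo-6-methoxyphenol | COc1cc(Br)cc(Br)c1O | intermediate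
3 | 2-amino-4,6-dibromophenol | Nc1cc(Br)cc(Br)c1O | starting material
4 | 3,5-dibromo-2-hydroxybenzenediazonium chloride | Oc1c(Br)cc(Br)cc1[N+]#N.[Cl-] | intermediate (not isolated)
5 | 2,4-dibromo-6-diazocyclohexa-2,4-dien-1-one | O=C1C(Br)=CC(Br)=CC1=[N+]=[N-] | intermediate
6 | 2,4-dibromo-6-(2,4-dibromo-6-methoxyphenoxy)phenol | COc1cc(Br)cc(Br)c1Oc1cc(Br)cc(Br)c1O | intermediate
7 | 3,5-dibromo-2-(3,5-dibromo-2-hydroxyphenoxy)phenol | Oc1cc(Br)cc(Br)c1Oc1cc(Br)cc(Br)c1O | target

Total step count: 4
Longest linear sequence: 3 steps (3 → 5 → 6 → 7, or 1 → 2 → 6 → 7)

Steps most likely to fail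

Step 3. The carbenoid may be diverted before the hindered, weakly nucleophilic OH of 2 captures it, through ring contraction, insertion into the product phenol to give oligo-ethers, or unproductive decomposition of the diazide. The fallback sets out from 2 and comes back to the route at 6, using nucleophilic aromatic substitution and a Baeyer–Villiger oxidation. The potassium phenoxide of 2 (K2CO3, DMF, 80 °C) should displace fluoride from commercial 2,4-dibromo-6-fluorobenzaldehyde, whose ortho-formyl group activates C–F far more than C–Br, to give 2,4-dibromo-6-(2,4-dibromo-6-methoxyphenoxy)benzaldehyde F1. Oxidation with mCPBA in CH2Cl2 should give 2,4-dibromo-6-(2,4-dibromo-6-methoxyphenoxy)phenyl formate F2, and methanolysis (K2CO3, MeOH) should give 6, which continues with step 4.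

Step 2. The diazide may be lost to thermal or photolytic decomposition during neutralisation, extraction and solvent exchange, or the poorly basic, poorly soluble amine may diazotise incompletely. The fallback sets out from 2 and comes back to the route at 7, avoiding any diazo compound. Commercial 2,4-dibromoanisole is converted by one-pot oxidative iodonium formation (I2, mCPBA, TfOH, CH2Cl2; iodination at the only free position ortho to OMe) into bis(3,5-dibromo-2-methoxyphenyl)iodonium triflate F3. Metal-free O-arylation of 2 with this salt (t-BuOK, THF, rt → 40 °C) should give 1,5-dibromo-2-(3,5-dibromo-2-methoxyphenoxy)-3-methoxybenzene F4. Double demethylation with BBr3 in CH2Cl2 should then give 7.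

Step 1. Over-bromination, or competing bromination para to the methoxy group, may give regioisomers that are hard to separate from 2. The fallback sets out from 5 and comes back to the route at 7; it replaces 2 by a commercial phenol of fixed bromine pattern and unmasks the second oxygen of ring A by oxidation instead of demethylation. Under the conditions of step 3, 5 and 3,5-dibromosalicylaldehyde should give 3,5-dibromo-2-(3,5-dibromo-2-hydroxyphenoxy)benzaldehyde F5. Baeyer–Villiger oxidation (mCPBA, CH2Cl2) should give 3,5-dibromo-2-(3,5-dibromo-2-hydroxyphenoxy)phenyl formate F6, and methanolysis (K2CO3, MeOH) should give 7.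

Further compounds
F1 | step 3 | 2,4-dibromo-6-(2,4-dibromo-6-methoxyphenoxy)benzaldehyde | COc1cc(Br)cc(Br)c1Oc1cc(Br)cc(Br)c1C=O
F2 | step 3 | 2,4-dibromo-6-(2,4-dibromo-6-methoxyphenoxy)phenyl formate | COc1cc(Br)cc(Br)c1Oc1cc(Br)cc(Br)c1OC=O
F3 | step 2 | bis(3,5-dibromo-2-methoxyphenyl)iodonium triflate | COc1c(Br)cc(Br)cc1[I+]c1cc(Br)cc(Br)c1OC.[O-]S(=O)(=O)C(F)(F)F
F4 | step 2 | 1,5-dibromo-2-(3,5-dibromo-2-methoxyphenoxy)-3-methoxybenzene | COc1cc(Br)cc(Br)c1Oc1cc(Br)cc(Br)c1OC
F5 | step 1 | 3,5-dibromo-2-(3,5-dibromo-2-hydroxyphenoxy)benzaldehyde | O=Cc1cc(Br)cc(Br)c1Oc1cc(Br)cc(Br)c1O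
F6 | step 1 | 3,5-dibromo-2-(3,5-dibromo-2-hydroxyphenoxy)phenyl formate | O=COc1cc(Br)cc(Br)c1Oc1cc(Br)cc(Br)c1O
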